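Its constants stand for no real mixture; what happens was integrated by code.

The easy step in this flask was the opening of substrate: its forward half-life is 0.13 min, so I called substrate and open intermediate together the pool and gave open intermediate in it the rough weight 0.811 from the equilibrium constant of 4.3. That weight was my convenience and not an equilibrium that holds, because the way back of open intermediate, at 0.0200 /s, is slower than its self-coupling at about 0.0579 /s.

substrate 2.1 M; solid partner 1.10 equiv; time 1.5 h

* at 1.5 h, what has stopped the reaction, if anything has (for what has run out or reacted, a solid counts together with what of it has only dissolved) (all of the substrate has reacted / it is still moving / forward and back rates have come level)
* how much target there is at 1.5 h, in percent of the substrate charged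
* how much homo product there is at 1.5 h, in percent of the substrate charged

- in percentages every species weighs as the substrate in it: one homo product counts as two
- for target the crystals are counted in
- a doubled species enters its step squared and goes two at a time
- as a solid, counted per litre of solution: solid partner, crystals
- at the start none of the solid partner is in solution
- the reaction counts as stopped when no species that holds the substrate changes by six tenths of a point or more over the second half of the time
- run time (flask): 1.5 h

    substrate ⇌ open intermediate (K1 = 4.3, k1 = 0.086 /s)
    fresh partner → second intermediate (k2 = 0.32 /s)
    open intermediate + second intermediate → target (k3 = 0.011 /M/s)
    2 open intermediate → homo product (k4 = 0.017 /M/s)
    solid partner ⇌ fresh partner, rate k5*(cs5 - [fresh partner]) while solid is left; crystals form when [fresh partner] > cs5 (cs5 = 2.1 M, k5 = 0.014 /s)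
    crystals ⇌ target, rate k6*(cs6 - [target]) while solid is left; crystals form when [target] > cs6 (cs6 = 0.091 M, k6 = 1.8 /s)

Open intermediate coupling with itself to homo product gives the pool a half-life of 0.355 min. Open intermediate also meets second intermediate to give target, but second intermediate comes from solid partner, which dissolves as fresh partner at up to 1.76 M/min, so the charge needs 1.31 min. Fresh partner has a half-life of 0.0361 min, far shorter than that, so I let [second intermediate] climb as this feed times the time. I carried one quantity, the crossing time, the moment when second intermediate takes open intermediate as fast as open intermediate takes itself, which came out at 0.867 min. That falls before the dissolving ends, and the self-coupling fall leaves 29.0% of the substrate in the pool by then. I took that share as target and the other 71.0% as homo product, with the substrate consumed.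

The forecast read all of the substrate has reacted, with 32% target and 68% homo product, on the ground that “dimerisation takes most of the substrate before much second intermediate is available”. The simulation gave all of the substrate has reacted, with 34.5% target and 65.5% homo product, so my figure for target lay 5.5 percentage points low.

In this flask, half of the dissolving was done by 0.681 min, close to half of my 1.31 min and earlier than the crossing time of 0.867 min. With 0.280 equiv of solid partner, the neighbour flask had a reckoned dissolving time of 0.333 min, well short of that crossing time, and it ended at 19.8% target and 80.2% homo product.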